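**Retrosynthetic overview**
1. The acid comes from its methyl ester. The C14=C15 (E) bond comes from a Julia–Kocienski olefination of a C1–C14 enal with the phenyltetrazolyl sulfone of (Z)-hex-3-en-1-ol. The enal comes from cross metathesis of a terminal alkene with crotonaldehyde.
2. Key C2–C3 bond: intermolecular Mukaiyama aldol-type addition of the silyl ketene acetal of methyl acetate to the peroxycarbenium ion released from a (5S)-3-methoxy-1,2-dioxolane, which is a masked methyl ketone.
3. The dioxolane comes from a 4-hydroperoxy-2-ketone, made by perhydrolysis with inversion of a (2R)-2,2,4-trisubstituted oxetane. This step sets C5.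
4. The oxetane comes from a 1,3-diol monomesylate, made by directed hydride opening of the Sharpless epoxide of (E)-3-methylundeca-2,10-dien-1-ol. That alcohol comes from carbocupration of ethyl but-2-ynoate.
5. Ring order: oxirane (made in step 3, opened in step 6), then oxetane (made in step 8, opened in step 9), then 1,2-dioxolane (made in step 12, kept). The dioxolane is the only ring of the target.

Assumption: with C1 = CO2H the SMILES reads (3R,5S,12E,14E,17Z). The carbinol carbon made in step 5 and the anomeric carbon of 17 and 18 are carried as epimer mixtures and drawn without a stereo mark, because steps 11 and 15 erase them.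

**Step 1**
Reactants: 1 8-bromooct-1-ene; 2 ethyl but-2-ynoate
Product: 5 ethyl (2E)-3-methylundeca-2,10-dienoate, via oct-7-en-1-ylmagnesium bromide 3 (not isolated), via oct-7-en-1-ylcopper 4 (not isolated)
Conditions: 1, Mg, THF, 25–40 °C; CuBr·SMe2 (1 equiv), −40 °C; 2 (0.8 equiv), −78 °C, 2 h; aq. NH4Cl at −78 °C
Reagents that add atoms: none
Why: Carbocupration (syn conjugate addition of an organocopper reagent to an ynoate) puts alkyl and copper on the same side of the triple bond at −78 °C, and protonation with retention places the chain trans to the ester (E, typically >95:5) while the remote terminal alkene stays inert.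

**Step 2**
Reactants: 5 ethyl (2E)-3-methylundeca-2,10-dienoate
Product: 6 (2E)-3-methylundeca-2,10-dien-1-ol
Conditions: i-Bu2AlH (2.3 equiv), CH2Cl2, −78 → 0 °C; aq. KNaC4H4O6
Reagents that add atoms: none
Why: Ester reduction by i-Bu2AlH is a clean 1,2-reduction that gives the allylic alcohol without touching either C=C bond or the E geometry.

**Step 3**
Reactants: 6 (2E)-3-methylundeca-2,10-dien-1-ol
Product: 7 [(2R,3R)-3-methyl-3-(oct-7-en-1-yl)oxiran-2-yl]methanol
Conditions: Ti(Oi-Pr)4 (10 mol %), D-(−)-diethyl tartrate (12 mol %), t-BuOOH (2 equiv, decane), 4 Å MS, CH2Cl2, −20 °C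
Reagents that add atoms: tert-butyl hydroperoxide, CC(C)(C)OO
Why: In the Sharpless asymmetric epoxidation only the alkene next to the titanium-bound hydroxyl reacts, and for geraniol-type (E)-3-methylalk-2-en-1-ols the D-(−)-tartrate catalyst gives the (2R,3R)-epoxide in about 95% ee, which sets the tertiary C–O centre (R) that later becomes C5.

**Step 4**
Reactants: 7 [(2R,3R)-3-methyl-3-(oct-7-en-1-yl)oxiran-2-yl]methanol
Product: 8 (2S,3R)-3-methyl-3-(oct-7-en-1-yl)oxirane-2-carbaldehyde
Conditions: Dess–Martin periodinane (1.3 equiv), NaHCO3, CH2Cl2, 0 → 25 °C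
Reagents that add atoms: none
Why: Buffered Dess–Martin oxidation stops at the aldehyde and neither opens the epoxide nor epimerises C2, whose descriptor becomes S only because the priorities change.

**Step 5**
Reactants: 8 (2S,3R)-3-methyl-3-(oct-7-en-1-yl)oxirane-2-carbaldehyde
Product: 9 1-[(2R,3R)-3-methyl-3-(oct-7-en-1-yl)oxiran-2-yl]ethan-1-ol (both carbinol epimers)
Conditions: MeMgBr (1.3 equiv), Et2O, −78 °C; aq. NH4Cl
Reagents that add atoms: methylmagnesium bromide, C[Mg]Br
Why: Grignard 1,2-addition to the aldehyde is far faster than epoxide opening at −78 °C, and the unselective new carbinol centre is harmless because step 11 erases it.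

**Step 6**
Reactants: 9 1-[(2R,3R)-3-methyl-3-(oct-7-en-1-yl)oxiran-2-yl]ethan-1-ol
Product: 10 (4R)-4-methyldodec-11-ene-2,4-diol (both C2 epimers)
Conditions: NaAlH2(OCH2CH2OMe)2 (3 equiv), THF, 0 → 25 °C
Reagents that add atoms: none
Why: In this hydroxyl-directed reductive epoxide opening the alkoxyaluminium hydride formed at the carbinol oxygen delivers hydride intramolecularly to the adjacent, less substituted epoxide carbon, which gives the 1,3-diol and leaves the tertiary C–O bond and its R configuration untouched.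

**Step 7**
Reactants: 10 (4R)-4-methyldodec-11-ene-2,4-diol
Product: 11 (4R)-4-hydroxy-4-methyldodec-11-en-2-yl methanesulfonate (both C2 epimers)
Conditions: MsCl (1.1 equiv), Et3N (1.5 equiv), CH2Cl2, −20 °C
Reagents that add atoms: methanesulfonyl chloride, CS(=O)(=O)Cl
Why: Chemoselective sulfonylation works because the secondary hydroxyl is mesylated at low temperature while the hindered tertiary hydroxyl does not react, and no stereocentre is affected.

**Step 8**
Reactants: 11 (4R)-4-hydroxy-4-methyldodec-11-en-2-yl methanesulfonate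
Product: 12 (2R)-2,4-dimethyl-2-(oct-7-en-1-yl)oxetane (both C4 epimers)
Conditions: KOt-Bu (1.4 equiv), THF, 0 → 25 °C
Reagents that add atoms: none
Why: In this intramolecular Williamson etherification (4-exo-tet) the tertiary alkoxide displaces the secondary mesylate with inversion at that disposable carbon, the tertiary C–O bond is retained (still R), and the low temperature keeps Grob fragmentation and elimination minor.

**Step 9**
Reactants: 12 (2R)-2,4-dimethyl-2-(oct-7-en-1-yl)oxetane
Product: 13 (4S)-4-hydroperoxy-4-methyldodec-11-en-2-ol (both C2 epimers)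
Conditions: anhydrous H2O2 (about 3 M in Et2O, 10 equiv), Me3SiOTf (0.2 equiv), Et2O, −78 → 0 °C, blast shield
Reagents that add atoms: hydrogen peroxide, OO
Why: In this Lewis acid-promoted oxetane perhydrolysis, silylation of the ring oxygen lets H2O2 attack the tertiary carbon, the one best able to carry positive charge, from the rear in a tight SN2-like opening, so C–O is exchanged for C–OO with inversion (R to S) and C5 of the target is set.

**Step 10**
Reactants: 13 (4S)-4-hydroperoxy-4-methyldodec-11-en-2-ol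
Product: 14 (4S)-4-[(tert-butyldimethylsilyl)peroxy]-4-methyldodec-11-en-2-ol (both C2 epimers)
Conditions: TBSCl (1.05 equiv), imidazole (1.5 equiv), DMF, 0 °C
Reagents that add atoms: tert-butyldimethylsilyl chloride, CC(C)(C)[Si](C)(C)Cl
Why: Chemoselective O-silylation works because the hydroperoxide is more acidic and, through the alpha effect, more nucleophilic than the secondary alcohol, so one equivalent of TBSCl caps only the OOH group.

**Step 11**
Reactants: 14 (4S)-4-[(tert-butyldimethylsilyl)peroxy]-4-methyldodec-11-en-2-ol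
Product: 15 (4S)-4-[(tert-butyldimethylsilyl)peroxy]-4-methyldodec-11-en-2-one
Conditions: Dess–Martin periodinane (1.3 equiv), NaHCO3, CH2Cl2, 0 → 25 °C
Reagents that add atoms: none
Why: Dess–Martin oxidation converts both carbinol epimers into one ketone under neutral conditions that the silyl peroxide and the alkene tolerate, and the fully substituted C4 centre cannot epimerise.

**Step 12**
Reactants: 15 (4S)-4-[(tert-butyldimethylsilyl)peroxy]-4-methyldodec-11-en-2-one
Product: 17 (5S)-3,5-dimethyl-5-(oct-7-en-1-yl)-1,2-dioxolan-3-ol (both C3 anomers), via hydroperoxy ketone 16 (not isolated)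
Conditions: 48% aq. HF, MeCN, 0 °C
Reagents that add atoms: none
Why: Acidic fluoride desilylation frees hydroperoxy ketone 16, whose OOH group adds at once to the ketone (5-exo-trig peroxyhemiketalisation) to close the 1,2-dioxolane, with C5 untouched and the anomeric C3 mixture irrelevant.

**Step 13**
Reactants: 17 (5S)-3,5-dimethyl-5-(oct-7-en-1-yl)-1,2-dioxolan-3-ol
Product: 18 (5S)-3-methoxy-3,5-dimethyl-5-(oct-7-en-1-yl)-1,2-dioxolane (both C3 anomers)
Conditions: MeOH, p-TsOH·H2O (5 mol %), 3 Å MS, 25 °C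
Reagents that add atoms: methanol, CO
Why: In this acid-catalysed ketal exchange the peroxyhemiketal ionises reversibly and methanol as solvent traps the cation, which gives the stable methyl peroxyketal as an anomer mixture that converges in step 15.

**Step 14**
Reactants: 19 methyl acetate
Product: 21 tert-butyl[(1-methoxyethenyl)oxy]dimethylsilane, via lithium enolate 20 (not isolated)
Conditions: LiN(i-Pr)2 (commercial solution, 1.05 equiv), THF, −78 °C; TBSCl (1.1 equiv), DMPU, −78 → 25 °C; distillation
Reagents that add atoms: tert-butyldimethylsilyl chloride, CC(C)(C)[Si](C)(C)Cl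
Why: Kinetic enolisation followed by O-silylation works because LiN(i-Pr)2 deprotonates methyl acetate completely at −78 °C and bulky TBSCl in the presence of DMPU silylates oxygen rather than carbon.

**Step 15 (key step)**
Reactants: 18 (5S)-3-methoxy-3,5-dimethyl-5-(oct-7-en-1-yl)-1,2-dioxolane; 21 tert-butyl[(1-methoxyethenyl)oxy]dimethylsilane
Product: 23 methyl 2-[(3R,5S)-3,5-dimethyl-5-(oct-7-en-1-yl)-1,2-dioxolan-3-yl]acetate, via peroxycarbenium ion 22 (not isolated)
Conditions: TiCl4 (1.1 equiv), 21 (2.5 equiv), CH2Cl2, −78 °C, 1 h; aq. NaHCO3; SiO2 or HPLC separation of the C3 epimers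
Reagents that add atoms: none
Why: In this Mukaiyama aldol-type addition (ketal variant) TiCl4 ionises the masked ketone 18 to peroxycarbenium ion 22, which the silyl ketene acetal attacks intermolecularly to forge C2–C3 with the O–O bond intact, and because C5 differentiates the two faces only weakly (methyl versus chain, slight preference for attack anti to the chain, about 1–2:1 expected) the (3R,5S) isomer with the acetate arm trans to the chain is secured by chromatographic separation from its C3 epimer and checked by NOE between the C3 methyl and the first chain CH2.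

**Step 16**
Reactants: 23 methyl 2-[(3R,5S)-3,5-dimethyl-5-(oct-7-en-1-yl)-1,2-dioxolan-3-yl]acetate; 24 (2E)-but-2-enal
Product: 25 methyl 2-{(3R,5S)-3,5-dimethyl-5-[(7E)-9-oxonon-7-en-1-yl]-1,2-dioxolan-3-yl}acetate
Conditions: 24 (5 equiv), second-generation Hoveyda–Grubbs catalyst RuCl2(H2IMes)(=CH-C6H4-2-Oi-Pr) (3 mol %), CH2Cl2, 40 °C
Reagents that add atoms: none
Why: Olefin cross metathesis of an unhindered terminal alkene with an excess of an electron-poor enal is selective for the cross product and strongly E (>20:1), and the neutral phosphine-free ruthenium carbene leaves the dialkyl peroxide, the ester and both stereocentres alone.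

**Step 17**
Reactants: 26 (3Z)-hex-3-en-1-ol; 27 1-phenyl-1H-tetrazole-5-thiol
Product: 28 5-{[(3Z)-hex-3-en-1-yl]sulfanyl}-1-phenyl-1H-tetrazole
Conditions: PPh3 (1.2 equiv), DIAD (1.2 equiv), THF, 0 → 25 °C
Reagents that add atoms: none
Why: In this Mitsunobu thioetherification the acidic tetrazolethiol displaces the activated primary alcohol under neutral conditions that leave the Z alkene in place.

**Step 18**
Reactants: 28 5-{[(3Z)-hex-3-en-1-yl]sulfanyl}-1-phenyl-1H-tetrazole
Product: 29 5-{[(3Z)-hex-3-en-1-yl]sulfonyl}-1-phenyl-1H-tetrazole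
Conditions: (NH4)6Mo7O24·4H2O (10 mol %), 30% aq. H2O2 (8 equiv), EtOH, 0 → 25 °C
Reagents that add atoms: hydrogen peroxide, OO
Why: Molybdate-catalysed sulfide oxidation takes sulfur to the sulfone much faster than it epoxidises an isolated disubstituted alkene.

**Step 19**
Reactants: 29 5-{[(3Z)-hex-3-en-1-yl]sulfonyl}-1-phenyl-1H-tetrazole; 25 methyl 2-{(3R,5S)-3,5-dimethyl-5-[(7E)-9-oxonon-7-en-1-yl]-1,2-dioxolan-3-yl}acetate
Product: 31 methyl 2-{(3R,5S)-3,5-dimethyl-5-[(7E,9E,12Z)-pentadeca-7,9,12-trien-1-yl]-1,2-dioxolan-3-yl}acetate, via potassium sulfonyl carbanion 30 (not isolated)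
Conditions: 29 (1.3 equiv), KN(SiMe3)2 (1.25 equiv), THF, −78 °C, 30 min; 25, −78 → 0 °C; aq. NH4Cl
Reagents that add atoms: none
Why: In this Julia–Kocienski olefination the preformed carbanion 30 adds to the enal within minutes at −78 °C, faster than it can deprotonate the ester, and Smiles rearrangement with loss of SO2 and the tetrazolone gives the new C14=C15 bond mainly E (usually at least 10:1 with enals), while the C12=C13 (E) and C17=C18 (Z) bonds and both ring stereocentres pass through unchanged.

**Step 20**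
Reactants: 31 methyl 2-{(3R,5S)-3,5-dimethyl-5-[(7E,9E,12Z)-pentadeca-7,9,12-trien-1-yl]-1,2-dioxolan-3-yl}acetate
Product: 33 2-{(3R,5S)-3,5-dimethyl-5-[(7E,9E,12Z)-pentadeca-7,9,12-trien-1-yl]-1,2-dioxolan-3-yl}acetic acid, via lithium carboxylate 32 (not isolated)
Conditions: LiOH·H2O (5 equiv), THF–MeOH–H2O 3:1:1, argon, 0 → 25 °C; 1 M HCl to pH 3 at 0 °C
Reagents that add atoms: lithium hydroxide, [Li+].[OH-]
Why: In this saponification hydroxide adds to the unhindered ester carbonyl much faster than it enolises it, the fully substituted dioxolane carbons carry no hydrogen for base-induced peroxide cleavage, and no stereocentre or alkene is touched, so acidification of 32 gives the target.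

**Compound list**
1 | 8-bromooct-1-ene | C=CCCCCCCBr | starting material
2 | ethyl but-2-ynoate | CC#CC(=O)OCC | starting material
3 | oct-7-en-1-ylmagnesium bromide | C=CCCCCCC[Mg]Br | intermediate
4 | oct-7-en-1-ylcopper | C=CCCCCCC[Cu] | intermediate
5 | ethyl (2E)-3-methylundeca-2,10-dienoate | C=CCCCCCC/C(C)=C/C(=O)OCC | intermediate
6 | (2E)-3-methylundeca-2,10-dien-1-ol | C=CCCCCCC/C(C)=C/CO | intermediate
7 | [(2R,3R)-3-methyl-3-(oct-7-en-1-yl)oxiran-2-yl]methanol | C=CCCCCCC[C@@]1(C)O[C@@H]1CO | intermediate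
8 | (2S,3R)-3-methyl-3-(oct-7-en-1-yl)oxirane-2-carbaldehyde | C=CCCCCCC[C@@]1(C)O[C@@H]1C=O | intermediate
9 | 1-[(2R,3R)-3-methyl-3-(oct-7-en-1-yl)oxiran-2-yl]ethan-1-ol, carbinol epimers | C=CCCCCCC[C@@]1(C)O[C@@H]1C(C)O | intermediate
10 | (4R)-4-methyldodec-11-ene-2,4-diol, C2 epimers | C=CCCCCCC[C@@](C)(O)CC(C)O | intermediate
11 | (4R)-4-hydroxy-4-methyldodec-11-en-2-yl methanesulfonate, C2 epimers | C=CCCCCCC[C@@](C)(O)CC(C)OS(C)(=O)=O | intermediate
12 | (2R)-2,4-dimethyl-2-(oct-7-en-1-yl)oxetane, C4 epimers | C=CCCCCCC[C@]1(C)CC(C)O1 | intermediate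
13 | (4S)-4-hydroperoxy-4-methyldodec-11-en-2-ol, C2 epimers | C=CCCCCCC[C@](C)(OO)CC(C)O | intermediate
14 | (4S)-4-[(tert-butyldimethylsilyl)peroxy]-4-methyldodec-11-en-2-ol, C2 epimers | C=CCCCCCC[C@](C)(OO[Si](C)(C)C(C)(C)C)CC(C)O | intermediate
15 | (4S)-4-[(tert-butyldimethylsilyl)peroxy]-4-methyldodec-11-en-2-one | C=CCCCCCC[C@](C)(OO[Si](C)(C)C(C)(C)C)CC(C)=O | intermediate
16 | (4S)-4-hydroperoxy-4-methyldodec-11-en-2-one | C=CCCCCCC[C@](C)(OO)CC(C)=O | intermediate
17 | (5S)-3,5-dimethyl-5-(oct-7-en-1-yl)-1,2-dioxolan-3-ol, C3 anomers | C=CCCCCCC[C@@]1(C)CC(C)(O)OO1 | intermediate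
18 | (5S)-3-methoxy-3,5-dimethyl-5-(oct-7-en-1-yl)-1,2-dioxolane, C3 anomers | C=CCCCCCC[C@@]1(C)CC(C)(OC)OO1 | intermediate
19 | methyl acetate | COC(C)=O | starting material
20 | lithium enolate of methyl acetate | C=C(OC)O[Li] | intermediate
21 | tert-butyl[(1-methoxyethenyl)oxy]dimethylsilane | C=C(OC)O[Si](C)(C)C(C)(C)C | intermediate
22 | (5S)-3,5-dimethyl-5-(oct-7-en-1-yl)-4,5-dihydro-1,2-dioxol-2-ium (peroxycarbenium ion) | C=CCCCCCC[C@@]1(C)CC(C)=[O+]O1 | intermediate
23 | methyl 2-[(3R,5S)-3,5-dimethyl-5-(oct-7-en-1-yl)-1,2-dioxolan-3-yl]acetate | C=CCCCCCC[C@@]1(C)C[C@](C)(CC(=O)OC)OO1 | intermediate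
24 | (2E)-but-2-enal (crotonaldehyde) | C/C=C/C=O | starting material
25 | methyl 2-{(3R,5S)-3,5-dimethyl-5-[(7E)-9-oxonon-7-en-1-yl]-1,2-dioxolan-3-yl}acetate | O=C/C=C/CCCCCC[C@@]1(C)C[C@](C)(CC(=O)OC)OO1 | intermediate
26 | (3Z)-hex-3-en-1-ol | CC/C=C\CCO | starting material
27 | 1-phenyl-1H-tetrazole-5-thiol | Sc1nnnn1-c1ccccc1 | starting material
28 | 5-{[(3Z)-hex-3-en-1-yl]sulfanyl}-1-phenyl-1H-tetrazole | CC/C=C\CCSc1nnnn1-c1ccccc1 | intermediate
29 | 5-{[(3Z)-hex-3-en-1-yl]sulfonyl}-1-phenyl-1H-tetrazole | CC/C=C\CCS(=O)(=O)c1nnnn1-c1ccccc1 | intermediate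
30 | potassium salt of the alpha-sulfonyl carbanion of 29 | [K+].CC/C=C\C[CH-]S(=O)(=O)c1nnnn1-c1ccccc1 | intermediate
31 | methyl 2-{(3R,5S)-3,5-dimethyl-5-[(7E,9E,12Z)-pentadeca-7,9,12-trien-1-yl]-1,2-dioxolan-3-yl}acetate | CC/C=C\C/C=C/C=C/CCCCCC[C@@]1(C)C[C@](C)(CC(=O)OC)OO1 | intermediate
32 | lithium 2-{(3R,5S)-3,5-dimethyl-5-[(7E,9E,12Z)-pentadeca-7,9,12-trien-1-yl]-1,2-dioxolan-3-yl}acetate | [Li+].CC/C=C\C/C=C/C=C/CCCCCC[C@@]1(C)C[C@](C)(CC(=O)[O-])OO1 | intermediate
33 | 2-{(3R,5S)-3,5-dimethyl-5-[(7E,9E,12Z)-pentadeca-7,9,12-trien-1-yl]-1,2-dioxolan-3-yl}acetic acid | CC/C=C\C/C=C/C=C/CCCCCC[C@@]1(C)C[C@](C)(CC(=O)O)OO1 | target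

**Step count**
- Total steps: 20.
- Longest linear sequence: 17 (steps 1–13, 15, 16, 19, 20).

**Three steps most likely to fail**

**Step 9 (oxetane perhydrolysis).** The yield is only moderate. Any opening with retention lowers the ee at C5, and in a carbinol epimer mixture this goes unseen. The fallback sets out from 10 and comes back at 15. It replaces trust in stereospecificity by a diastereomeric purge.
- Mixture 10 is sorted with immobilised Candida antarctica lipase B and vinyl acetate (MTBE, 25 °C). The lipase acetylates only the (2R) carbinol, giving (2R,4R)-4-hydroxy-4-methyldodec-11-en-2-yl acetate F1, which is kept in reserve.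
- Untouched (2S,4R)-4-methyldodec-11-ene-2,4-diol F2 is separated on silica.
- MsCl/Et3N converts it into (2S,4R)-4-hydroxy-4-methyldodec-11-en-2-yl methanesulfonate F3.
- KOt-Bu closes this to the single isomer (2R,4R)-2,4-dimethyl-2-(oct-7-en-1-yl)oxetane F4.
- Perhydrolysis then gives (2R,4S)-4-hydroperoxy-4-methyldodec-11-en-2-ol F5. Any retention product is now a diastereomer, visible by NMR and removable by chromatography.
- TBSCl/imidazole gives (2R,4S)-4-[(tert-butyldimethylsilyl)peroxy]-4-methyldodec-11-en-2-ol F6, and Dess–Martin oxidation delivers stereochemically upgraded 15.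

**Step 15 (facial selectivity and epimer separation).** The fallback sets out from 18 and comes back at 23. It replaces substrate control by auxiliary control within the same bond construction.
- Commercial (4S)-3-acetyl-4-(propan-2-yl)-1,3-thiazolidine-2-thione is treated with TiCl4 and i-Pr2NEt (CH2Cl2, −78 °C) and then with 18 and SnCl4.
- This gives 2-[(3R,5S)-3,5-dimethyl-5-(oct-7-en-1-yl)-1,2-dioxolan-3-yl]-1-[(4S)-4-(propan-2-yl)-2-sulfanylidene-1,3-thiazolidin-3-yl]ethan-1-one F7.
- The auxiliary adds a reagent bias to the attack. Every unwanted isomer, including any that stems from (5R) material, becomes a yellow diastereomer that is easy to follow and separate on silica.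
- MeOH with imidazole (CH2Cl2, 25 °C) then releases 23.

**Step 19 (E/Z ratio and a carbanion next to a beta-peroxy ester).** The fallback sets out from 23 (and 26) and comes back at 31. It forms C13–C14 by cross-coupling instead of C14=C15 by olefination.
- 23 undergoes cross metathesis with vinylboronic acid pinacol ester (second-generation Hoveyda–Grubbs catalyst, CH2Cl2, 40 °C). The product is methyl 2-{(3R,5S)-3,5-dimethyl-5-[(7E)-8-(4,4,5,5-tetramethyl-1,3,2-dioxaborolan-2-yl)oct-7-en-1-yl]-1,2-dioxolan-3-yl}acetate F8.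
- Separately, 26 is oxidised with Dess–Martin periodinane to (3Z)-hex-3-enal F9, which is used at once.
- Takai olefination (CrCl2, CHI3, THF, 0 °C) converts it into (1E,4Z)-1-iodohepta-1,4-diene F10.
- Suzuki–Miyaura coupling of F8 with F10 (Pd(PPh3)4 5 mol %, aq. K3PO4, THF, 25 °C) retains both alkene geometries and gives 31 without any strong base.

**Further compounds**
F1 | step 9 | (2R,4R)-4-hydroxy-4-methyldodec-11-en-2-yl acetate | C=CCCCCCC[C@@](C)(O)C[C@@H](C)OC(C)=O
F2 | step 9 | (2S,4R)-4-methyldodec-11-ene-2,4-diol | C=CCCCCCC[C@@](C)(O)C[C@H](C)O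
F3 | step 9 | (2S,4R)-4-hydroxy-4-methyldodec-11-en-2-yl methanesulfonate | C=CCCCCCC[C@@](C)(O)C[C@H](C)OS(C)(=O)=O
F4 | step 9 | (2R,4R)-2,4-dimethyl-2-(oct-7-en-1-yl)oxetane | C=CCCCCCC[C@]1(C)C[C@@H](C)O1
F5 | step 9 | (2R,4S)-4-hydroperoxy-4-methyldodec-11-en-2-ol | C=CCCCCCC[C@](C)(OO)C[C@@H](C)O
F6 | step 9 | (2R,4S)-4-[(tert-butyldimethylsilyl)peroxy]-4-methyldodec-11-en-2-ol | C=CCCCCCC[C@](C)(OO[Si](C)(C)C(C)(C)C)C[C@@H](C)O
F7 | step 15 | 2-[(3R,5S)-3,5-dimethyl-5-(oct-7-en-1-yl)-1,2-dioxolan-3-yl]-1-[(4S)-4-(propan-2-yl)-2-sulfanylidene-1,3-thiazolidin-3-yl]ethan-1-one | C=CCCCCCC[C@@]1(C)C[C@](C)(CC(=O)N2[C@@H](C(C)C)CSC2=S)OO1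
F8 | step 19 | methyl 2-{(3R,5S)-3,5-dimethyl-5-[(7E)-8-(4,4,5,5-tetramethyl-1,3,2-dioxaborolan-2-yl)oct-7-en-1-yl]-1,2-dioxolan-3-yl}acetate | CC1(C)OB(/C=C/CCCCCC[C@@]2(C)C[C@](C)(CC(=O)OC)OO2)OC1(C)C
F9 | step 19 | (3Z)-hex-3-enal | CC/C=C\CC=O
F10 | step 19 | (1E,4Z)-1-iodohepta-1,4-diene | CC/C=C\C/C=C/I
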